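## Structural features

The target is a 2,3,4-trisubstituted tetrahydrofuran (ring A: O1, C2, C3, C4, C5) with four contiguous stereocentres, three on the ring (2S,3R,4R) and one exocyclic (C7, S). C2 carries a 4-hydroxy-3-methoxyphenyl group, C3 a CH2O unit (C6) esterified with (E)-p-coumaric acid, and C4 the benzylic carbinol C7 bearing the second guaiacyl ring; the C2 aryl group is trans to C6 and C6 is cis to C7. The fragile groups are the three free phenols, the enoate (sensitive to hydride, borane, organometallics and base) and two electron-rich benzylic C–O bonds (C2–O1 and C7–OH); C7–OH sits 1,4 to the C6 oxygen, so acid closes a second oxolane ring. The real difficulty is the 3,4-cis arrangement, which is labile once C7 is a ketone because C4 is then enolisable and O1 is β to the carbonyl group. Added to this are the control of C7 next to a ring stereocentre and the need to tell C5 (ether carbon) from C6 (ester carbon). The key step uses the fact that C4 bears an exocyclic carbon C7 carrying an aryl group and an oxygen: this is what is left when a six-membered ring O1–C2–C3–C7–C4–C5 expels C7 as an aroyl group while the C3–C4 bond forms. Since that 1,2-shift retains C3 and inverts C4, the 2,3-trans/3,4-cis pattern of ring A maps onto a tetrahydropyran whose substituents at the three carbons concerned are all equatorial.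

## Logic of the disconnections

25 ⇒ 24. The three phenolic O–H bonds are traced back to O–Si bonds. The phenols are the most acidic and most easily oxidised sites and stay masked to the end. The forward step must be a buffered fluoride cleavage that neither transesterifies the enoate nor ionises C7–OH.

24 ⇒ 20 + 23. The acyl C–O bond at the C6 oxygen is cut. The enoate would not survive hydride, borane, Grignard or aluminium reagents, so it is attached after all of them; the cut removes nine carbons. The forward step must acylate the primary C6–OH and leave the hindered benzylic C7–OH alone.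

23 ⇒ 21 (through 22). One phenolic O–Si bond is cut; the acid must be free while its phenol is masked, which requires selective hydrolysis of a silyl ester beside an aryl silyl ether.

20 ⇒ 19. The O–Si bond at C6 is cut. A silyl group different in kind from those on the phenols lets C6–OH be released alone. The forward step must not expose the C7 carbinol to protic acid.

19 ⇒ 18. The C7–H bond is cut, returning the carbinol to the aryl ketone that the ring contraction delivers; one stereocentre disappears. The forward step needs reagent control of the C7 face and must follow the ring contraction at once, so that C4 cannot epimerise and O1 cannot be lost from C5 through the enol.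

18 ⇒ 16 (through 17). The C3–C4 bond of ring A is cut and C3 is rejoined to C7; ring A becomes a tetrahydropyran in which C7 is the ring carbinol carbon (pyran C4) and C4 carries a sulfonate (pyran C5). The labile 3,4-cis tetrahydrofuran is exchanged for an all-equatorial chair that can be assembled under thermodynamic control. The forward step demands an equatorial sulfonate cis to the C3 substituent and activation that does not ionise the tertiary benzylic oxygen.

16 ⇒ 15. The S–O bond is cut. The forward step must sulfonylate the secondary hydroxyl beside a tertiary one.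

15 ⇒ 11 + 13 (through 14). The pyran C4–aryl bond (the later C7–aryl bond) is cut, removing the second aryl ring. The configuration created at this carbon is erased in the shift, so only addition in preference to enolisation is demanded.

13 ⇒ 12. One O–Si bond; a phenol protection.

11 ⇒ 10 ⇒ 8 (through 9). The pyran C5–O bond and one C6–H bond are cut. The enone of 8 gives a regiodefined enolate away from C3, and the C5 configuration is then put under thermodynamic control. The forward steps need clean enolate oxidation and an epimerisation that leaves the ketone at pyran C4.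

8 ⇒ 7 ⇒ 5 (through 6). The O–Si bond and the C3–C6 bond are cut. The one-carbon unit enters as an electrophile at the only kinetically acidic position, anti to the C2 aryl group.

5 ⇒ 2 + 3 (through 4). The O1–C6 and C2–C3 bonds of the pyranone (later O1–C5 and C2–C3 of ring A) are cut, a [4+2] disconnection. 3 supplies four carbons with the carbonyl and the enone in place, and the absolute configuration of the whole molecule is set here by a catalyst.

2 ⇒ 1. One O–Si bond; a phenol protection.

## Other disconnections considered

Alternative 1: The cut removes O1–C2 and C3–C4 of ring A and ties the C7 oxygen to C6 as a lactone. In the forward step the potassium alkoxide of the cis-epoxy alcohol A1 adds to the arylidene malonate A2, the malonate carbanion opens the epoxide at the nearer carbon, and the freed benzylic alkoxide closes onto the syn ester to give the bicyclic lactone ester A3.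
- In its favour: two rings and three bonds form in one flask from two aldehyde-derived pieces. C4 and C7 come stereospecifically from the epoxide (inversion at C4, retention at C7). The lactone distinguishes C6 from C5 without protecting groups. Dealkoxycarbonylation and hydride reduction of A3 would meet the chosen route at 20.
- Against it here: A1 is a cis epoxide with an electron-rich aryl group; enantioselective access to cis aryl glycidols is less developed than to trans ones, and its benzylic C–O bond is acid-labile. Under base the epoxy alkoxide can undergo Payne rearrangement. The oxa-Michael addition to an electron-rich acceptor is reversible. The carbanion must attack C4 and not the activated benzylic carbon. The orientation of the C2 aryl group has no strong control element. Halide-mediated dealkoxycarbonylation near 150 °C would stress two benzylic C–O bonds.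
- Comparison: on step count (about three fewer) and convergence this alternative is the better plan. On C4 it is the equal of the chosen plan, since both transfer configuration stereospecifically. On C2, on regiochemistry and on the number of competing ionic pathways the single concerted shift of the chosen plan is the safer mechanism.

Alternative 2: The cut removes C2–C3 and C4–C5, a [3+2] disconnection across ring A. Fluoride desilylates the α-chloro ether A4 to a nonstabilised aryl carbonyl ylide, which adds to the double bond of the (S)-butenolide A5 and gives the bicyclic lactone A6.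
- In its favour: this is the most convergent plan; ring A and two C–C bonds arise in one step. The C7 stereocentre of A5 shields one face, so C3 and C4 follow from it and the cis ring fusion is automatic. The lactone again separates C6 from C5. After A6 only hydride reduction, selective acylation and deallylation with Pd(PPh3)4 (zerovalent palladium) remain, about nine steps in all.
- Against it here: the exo or endo placement of the C2 aryl group has no reliable control with a nonstabilised ylide. The γ-hydrogen of A5 is benzylic, allylic and vinylogously acidic, so basic fluoride can racemise it through a 2-oxyfuran. A4 with an electron-rich aryl group ionises easily and would be hard to handle. The allyl ethers exclude borane reagents downstream.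
- Comparison: this alternative is better in step count and convergence and equal in differentiating C5 from C6. It is weaker in securing the absolute configuration (C7 is carried through a base-labile intermediate, whereas the chosen plan creates C7 last under catalyst control) and in controlling C2.

Alternative 3: The cut removes C2–H, C7–H and the two lactone C–O bonds (O1–C5 and the C7 oxygen to C6), leading back to the diaroylsuccinate A7. RuCl(p-cymene)[(S,S)-TsDPEN] with HCO2H/Et3N reduces both ketones of the epimerising A7, and each new alkoxide lactonises onto the ester of the other half to give the twofold-symmetric bis-lactone A8.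
- In its favour: a single catalytic step would fix all four stereocentres, and A7 is a few steps from 1 by oxidative dimerisation of a β-keto ester. Symmetry halves the effort, and the diexo cis-fused bis-lactone is the natural thermodynamic sink. Epimerisation, which the chosen plan must avoid at C4, is used here productively.
- Against it here: the target is not symmetric. C5 must end as an ether CH2 and C6 as an acylated CH2O beside a free C7–OH, so A8 has to be desymmetrised after both lactones are reduced. Two chemically identical halves can only be told apart statistically, and double ring closure would give the furofuran. The double dynamic reduction must also select one of several diastereomers.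
- Comparison: on stereochemical economy and on the length of the way to a stereodefined core this alternative is the better plan. On the central problem of this target, the distinction of C5 from C6, the chosen plan is better, because the two carbons come from different reagents from the start. In overall step count the two are about equal once the desymmetrisation is included.

Key step: step 10

Remarks on the chemistry (assumptions):
- Ar = 3-methoxy-4-(triisopropylsilyloxy)phenyl. Pyran intermediates are numbered O1, C2 (aryl), C3 (CH2O), C4 (carbonyl or carbinol), C5 (oxygenated), C6 (CH2). On ring contraction pyran C4 becomes C7, pyran C5 becomes C4 and pyran C6 becomes C5; O1, C2 and C3 keep their numbers.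
- The descriptors of 16 (2S,3R,4S,5S; sulfonate cis to the C3 substituent) and of 18 (2S,3R,4R) were derived independently from the target and are linked consistently by a shift with retention at C3 and inversion at the sulfonate carbon; no structural correction was needed.
- Protecting groups are chosen for the end-game: triisopropylsilyl on the two guaiacyl phenols, triethylsilyl on the C6 oxygen, tert-butyldimethylsilyl on the coumarate phenol.
- (S)-BINOL is taken as the ligand antipode that sends the diene to the Si face of the aldehyde, as in the related allylation with the same catalyst; the mirror-image ligand would be used if the sense proved opposite.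

## Route

Step 1
Reactants: 1 vanillin
Product: 2 3-methoxy-4-(triisopropylsilyloxy)benzaldehyde
Conditions: i-Pr3SiCl, imidazole, DMF, rt
Reagents that add atoms: chlorotriisopropylsilane, CC(C)[Si](Cl)(C(C)C)C(C)C
Why: Silylation of a phenol with a silyl chloride and imidazole; the triisopropylsilyl ether should survive amide base, hydride, Grignard, aluminium and buffered HF reagents and leave only with fluoride ion in the last step.

Step 2
Reactants: 2 3-methoxy-4-(triisopropylsilyloxy)benzaldehyde; 3 (E)-1-methoxy-3-(trimethylsilyloxy)buta-1,3-diene
Product: 5 (S)-2-Ar-2,3-dihydro-4H-pyran-4-one, via Mukaiyama aldol adduct 4 (not isolated)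
Conditions: (S)-1,1'-bi-2-naphthol (20 mol %), Ti(Oi-Pr)4 (10 mol %), CF3CO2H (cat.), 4 Å MS, Et2O, −20 °C; then CF3CO2H, CH2Cl2, 0 °C
Reagents that add atoms: none
Why: Catalytic asymmetric hetero-Diels–Alder reaction in its Mukaiyama aldol/cyclisation form; the binaphthol–titanium catalyst should direct the diene to the Si face of the aldehyde and so set C2 as S, and acid closes 4 to the pyranone with loss of methanol.

Step 3
Reactants: 5 (S)-2-Ar-2,3-dihydro-4H-pyran-4-one
Product: 7 (2S,3R)-2-Ar-3-(hydroxymethyl)-2,3-dihydro-4H-pyran-4-one, via lithium enolate 6 (not isolated)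
Conditions: LiN(i-Pr)2, THF, −78 °C; HCHO (gas, from cracked (CH2O)n), −78 °C; AcOH, −78 °C
Reagents that add atoms: formaldehyde, C=O
Why: Kinetic α'-deprotonation of the vinylogous ester at C3 followed by aldol addition to monomeric formaldehyde; the electrophile should enter anti to the C2 aryl group to give the 2,3-trans product, which is also the thermodynamic isomer at this enolisable centre.

Step 4
Reactants: 7 (2S,3R)-2-Ar-3-(hydroxymethyl)-2,3-dihydro-4H-pyran-4-one
Product: 8 (2S,3R)-2-Ar-3-[(triethylsilyloxy)methyl]-2,3-dihydro-4H-pyran-4-one
Conditions: Et3SiCl, imidazole, CH2Cl2, 0 °C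
Reagents that add atoms: chlorotriethylsilane, CC[Si](Cl)(CC)CC
Why: Silylation of a primary alcohol under mild base that does not provoke retro-aldol loss of formaldehyde; the triethylsilyl ether is the one silyl group that can later be removed by buffered HF while the aryl silyl ethers stay.

Step 5
Reactants: 8 (2S,3R)-2-Ar-3-[(triethylsilyloxy)methyl]-2,3-dihydro-4H-pyran-4-one
Product: 10 (2S,3R)-2-Ar-5-hydroxy-3-[(triethylsilyloxy)methyl]tetrahydropyran-4-one as a mixture of C5 epimers, via potassium enolate 9 (not isolated)
Conditions: K[HB(s-Bu)3], THF, −78 °C; then 3-phenyl-2-(phenylsulfonyl)oxaziridine, −78 °C; AcOH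
Reagents that add atoms: 3-phenyl-2-(phenylsulfonyl)oxaziridine, O=S(=O)(c1ccccc1)N1OC1c1ccccc1
Why: Conjugate hydride addition to the enone gives the C4–C5 enolate regiospecifically (away from C3, so the silyloxy group cannot be eliminated), and oxidation of this enolate with the N-sulfonyloxaziridine (Davis hydroxylation) places oxygen on C5; the potassium enolate is used to limit interception by the imine by-product. Axial attack is expected to favour the C5 epimer with the hydroxyl trans to the C3 substituent, so C5 is corrected in step 6.

Step 6
Reactants: 10 (2S,3R)-2-Ar-5-hydroxy-3-[(triethylsilyloxy)methyl]tetrahydropyran-4-one (C5 epimers)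
Product: 11 (2S,3R,5S)-2-Ar-5-hydroxy-3-[(triethylsilyloxy)methyl]tetrahydropyran-4-one
Conditions: 1,8-diazabicyclo[5.4.0]undec-7-ene (0.2 equiv), CH2Cl2, 0 °C to rt
Reagents that add atoms: none
Why: Base-mediated epimerisation of an α-hydroxy ketone through its enol; the isomer with aryl, silyloxymethyl and hydroxyl groups all equatorial and the hydroxyl hydrogen-bonded to the carbonyl group should be the thermodynamic sink. The carbonyl group is expected to stay at C4 because the transposed ketol would place it next to the C6–O1 ether carbon.

Step 7
Reactants: 12 4-bromo-2-methoxyphenol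
Product: 13 (4-bromo-2-methoxyphenoxy)triisopropylsilane
Conditions: i-Pr3SiCl, imidazole, DMF, rt
Reagents that add atoms: chlorotriisopropylsilane, CC(C)[Si](Cl)(C(C)C)C(C)C
Why: Phenol silylation; the silyl ether para to the bromide cannot migrate to the carbanion centre in the next step.

Step 8
Reactants: 11 (2S,3R,5S)-2-Ar-5-hydroxy-3-[(triethylsilyloxy)methyl]tetrahydropyran-4-one; 13 (4-bromo-2-methoxyphenoxy)triisopropylsilane
Product: 15 (2S,3R,4S,5S)-2,4-di-Ar-3-[(triethylsilyloxy)methyl]tetrahydropyran-4,5-diol, via arylmagnesium bromide 14 (not isolated)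
Conditions: 13, Mg, THF, rt (3 equiv of 14); then 11, THF, −78 to −20 °C; aq. NH4Cl
Reagents that add atoms: none
Why: Grignard addition to an α-hydroxy ketone; the first equivalent forms the magnesium alkoxide and the chelated carbonyl group should take the aryl group from the equatorial direction to give the axial tertiary alcohol. The configuration at this carbon is erased in step 10, so its facial selectivity does not affect the outcome.

Step 9
Reactants: 15 (2S,3R,4S,5S)-2,4-di-Ar-3-[(triethylsilyloxy)methyl]tetrahydropyran-4,5-diol
Product: 16 (2S,3R,4S,5S)-2,4-di-Ar-4-hydroxy-3-[(triethylsilyloxy)methyl]tetrahydropyran-5-yl methanesulfonate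
Conditions: MsCl (1.3 equiv), pyridine, CH2Cl2, 0 °C to rt
Reagents that add atoms: methanesulfonyl chloride, CS(Cl)(=O)=O
Why: Selective sulfonylation of the secondary hydroxyl of a secondary/tertiary diol; pyridine avoids the sulfene pathway, so the tertiary benzylic hydroxyl should stay free, and the gauche relation of the two oxygens prevents epoxide closure.

Step 10
Reactants: 16 (2S,3R,4S,5S)-2,4-di-Ar-4-hydroxy-3-[(triethylsilyloxy)methyl]tetrahydropyran-5-yl methanesulfonate
Product: 18 (2S,3R,4R)-2-Ar-4-(Ar-carbonyl)-3-[(triethylsilyloxy)methyl]tetrahydrofuran, via diethylaluminium alkoxide 17 (not isolated)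
Conditions: AlEt3 (3 equiv), CH2Cl2, −78 to −20 °C; cold aq. potassium sodium tartrate
Reagents that add atoms: none
Why: AlEt3 deprotonates the tertiary hydroxyl to give alkoxide 17 and a second equivalent binds a sulfonyl oxygen; the pyran C3–C4 bond, the only bond of the carbinol carbon antiperiplanar to the equatorial C5–O bond, then shifts from pyran C4 to pyran C5 as the mesylate leaves and the aluminium alkoxide collapses to the aryl ketone (semipinacol rearrangement of a 2-sulfonyloxy tertiary alcohol). The closest known reaction types are the organoaluminium-promoted pinacol-type rearrangement of β-mesyloxy alcohols and the ring contractions of 2-sulfonyloxycyclohexanols and of pyranoside sulfonates to acylcyclopentanes and formyl furanosides. Ring A is closed by ring contraction through a concerted 1,2-alkyl shift (new bond C3–C4 of the target, pyran C4 extruded as C7), so no cyclisation mode in the Baldwin sense is involved. The one new stereocentre, C4 of ring A, is fixed by inversion at the mesylate carbon while the migrating C3 keeps its configuration; from the chair with the C2 aryl group, the C3 substituent and the mesylate equatorial this places the aroyl group cis to C6 and leaves the C2 aryl group trans to C6, that is (2S,3R,4R). The selectivity needed is ring-bond migration in preference to aryl migration, epoxide closure and ionisation at the benzylic carbon: the first two would need a leaving group anti to the aryl group or to the oxygen, which the equatorial mesylate denies in either C4 epimer, and early formation of the alkoxide next to an electron-rich aryl donor should favour the push–pull shift over loss of the tertiary oxygen. The cis ketone is formed without passing through an enol, and the cold, non-basic conditions and tartrate work-up are chosen so that it is neither epimerised nor opened by retro-oxa-Michael reaction before step 11.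

Step 11
Reactants: 18 (2S,3R,4R)-2-Ar-4-(Ar-carbonyl)-3-[(triethylsilyloxy)methyl]tetrahydrofuran
Product: 19 (2S,3R,4R)-2-Ar-4-[(S)-Ar(hydroxy)methyl]-3-[(triethylsilyloxy)methyl]tetrahydrofuran
Conditions: (R)-1-methyl-3,3-diphenyl-tetrahydro-1H,3H-pyrrolo[1,2-c][1,3,2]oxazaborole (0.2 equiv), BH3·SMe2, THF, −30 °C; MeOH
Reagents that add atoms: none
Why: Corey–Bakshi–Shibata reduction; with the aryl group as the large substituent the (R)-catalyst should deliver hydride to the Re face of C7 and give the S carbinol (the (S)-catalyst gives the R alcohol from aryl methyl ketones). The neutral, cold conditions leave C4 untouched, the labile ketone is removed directly after it is formed, and no alkene is yet present for borane to attack.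

Step 12
Reactants: 19 (2S,3R,4R)-2-Ar-4-[(S)-Ar(hydroxy)methyl]-3-[(triethylsilyloxy)methyl]tetrahydrofuran
Product: 20 {(2S,3R,4R)-2-Ar-4-[(S)-Ar(hydroxy)methyl]tetrahydrofuran-3-yl}methanol
Conditions: HF·pyridine, pyridine, THF, 0 °C
Reagents that add atoms: none
Why: Cleavage of a primary alkyl triethylsilyl ether with pyridine-buffered HF, under which hindered aryl triisopropylsilyl ethers should react far more slowly; the near-neutral medium should not ionise the electron-rich C7 carbinol, which under protic acid would be captured by the freed C6 hydroxyl.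

Step 13
Reactants: 21 p-coumaric acid
Product: 23 (E)-3-[4-(tert-butyldimethylsilyloxy)phenyl]acrylic acid, via bis-silylated coumarate 22 (not isolated)
Conditions: t-BuMe2SiCl (2.3 equiv), imidazole, DMF, rt; then AcOH/THF/H2O, rt
Reagents that add atoms: tert-butylchlorodimethylsilane, CC(C)(C)[Si](C)(C)Cl
Why: Exhaustive silylation followed by selective hydrolysis of the silyl ester, whose acyl–O–Si bond is far more labile to aqueous acid than the aryl–O–Si bond.

Step 14
Reactants: 20 {(2S,3R,4R)-2-Ar-4-[(S)-Ar(hydroxy)methyl]tetrahydrofuran-3-yl}methanol; 23 (E)-3-[4-(tert-butyldimethylsilyloxy)phenyl]acrylic acid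
Product: 24 {(2S,3R,4R)-2-Ar-4-[(S)-Ar(hydroxy)methyl]tetrahydrofuran-3-yl}methyl (E)-3-[4-(tert-butyldimethylsilyloxy)phenyl]acrylate
Conditions: 23 (1.05 equiv), EDC·HCl, 4-(dimethylamino)pyridine (0.1 equiv), CH2Cl2, −10 to 0 °C
Reagents that add atoms: none
Why: Steglich esterification; the primary C6 hydroxyl should react much faster than the secondary benzylic C7 hydroxyl, which is flanked by the ring and an aryl group, so one equivalent of acid at low temperature should give the mono-ester.

Step 15
Reactants: 24 {(2S,3R,4R)-2-Ar-4-[(S)-Ar(hydroxy)methyl]tetrahydrofuran-3-yl}methyl (E)-3-[4-(tert-butyldimethylsilyloxy)phenyl]acrylate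
Product: 25 {(2S,3R,4R)-2-(4-hydroxy-3-methoxyphenyl)-4-[(S)-hydroxy(4-hydroxy-3-methoxyphenyl)methyl]tetrahydrofuran-3-yl}methyl (E)-3-(4-hydroxyphenyl)acrylate (CNP0330050.2)
Conditions: Bu4NF (3.5 equiv), AcOH (3.5 equiv), THF, 0 °C
Reagents that add atoms: none
Why: Fluoride cleavage of the three aryl silyl ethers; acetic acid buffers the phenoxides so that the enoate should not be transesterified or migrate to C7–OH, and no acid strong enough to ionise the benzylic C–O bonds is present.

## Compound list

1 | vanillin | COc1cc(C=O)ccc1O | starting material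
2 | 3-methoxy-4-(triisopropylsilyloxy)benzaldehyde | COc1cc(C=O)ccc1O[Si](C(C)C)(C(C)C)C(C)C | intermediate
3 | (E)-1-methoxy-3-(trimethylsilyloxy)buta-1,3-diene | CO/C=C/C(=C)O[Si](C)(C)C | starting material
4 | (S,E)-5-Ar-1-methoxy-5-(trimethylsilyloxy)pent-1-en-3-one (Mukaiyama aldol adduct) | CO/C=C/C(=O)C[C@H](O[Si](C)(C)C)c1ccc(O[Si](C(C)C)(C(C)C)C(C)C)c(OC)c1 | intermediate (not isolated)
5 | (S)-2-Ar-2,3-dihydro-4H-pyran-4-one | O=C1C[C@@H](c2ccc(O[Si](C(C)C)(C(C)C)C(C)C)c(OC)c2)OC=C1 | intermediate
6 | lithium enolate of 5 (C3=C4–OLi) | [Li]OC1=C[C@@H](c2ccc(O[Si](C(C)C)(C(C)C)C(C)C)c(OC)c2)OC=C1 | intermediate (not isolated)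
7 | (2S,3R)-2-Ar-3-(hydroxymethyl)-2,3-dihydro-4H-pyran-4-one | [C@H]1(c2ccc(O[Si](C(C)C)(C(C)C)C(C)C)c(OC)c2)OC=CC(=O)[C@@H]1CO | intermediate
8 | (2S,3R)-2-Ar-3-[(triethylsilyloxy)methyl]-2,3-dihydro-4H-pyran-4-one | [C@H]1(c2ccc(O[Si](C(C)C)(C(C)C)C(C)C)c(OC)c2)OC=CC(=O)[C@@H]1CO[Si](CC)(CC)CC | intermediate
9 | potassium C4–C5 enolate of the tetrahydropyranone | [C@H]1(c2ccc(O[Si](C(C)C)(C(C)C)C(C)C)c(OC)c2)OCC=C(O[K])[C@@H]1CO[Si](CC)(CC)CC | intermediate (not isolated)
10 | (2S,3R)-2-Ar-5-hydroxy-3-[(triethylsilyloxy)methyl]tetrahydropyran-4-one, mixture of C5 epimers | [C@H]1(c2ccc(O[Si](C(C)C)(C(C)C)C(C)C)c(OC)c2)OCC(O)C(=O)[C@@H]1CO[Si](CC)(CC)CC | intermediate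
11 | (2S,3R,5S)-2-Ar-5-hydroxy-3-[(triethylsilyloxy)methyl]tetrahydropyran-4-one (all substituents equatorial) | [C@H]1(c2ccc(O[Si](C(C)C)(C(C)C)C(C)C)c(OC)c2)OC[C@H](O)C(=O)[C@@H]1CO[Si](CC)(CC)CC | intermediate
12 | 4-bromo-2-methoxyphenol | COc1cc(Br)ccc1O | starting material
13 | (4-bromo-2-methoxyphenoxy)triisopropylsilane | COc1cc(Br)ccc1O[Si](C(C)C)(C(C)C)C(C)C | intermediate
14 | [3-methoxy-4-(triisopropylsilyloxy)phenyl]magnesium bromide | COc1cc([Mg]Br)ccc1O[Si](C(C)C)(C(C)C)C(C)C | intermediate (not isolated)
15 | (2S,3R,4S,5S)-2,4-di-Ar-3-[(triethylsilyloxy)methyl]tetrahydropyran-4,5-diol | [C@H]1(c2ccc(O[Si](C(C)C)(C(C)C)C(C)C)c(OC)c2)OC[C@H](O)[C@@](O)(c3ccc(O[Si](C(C)C)(C(C)C)C(C)C)c(OC)c3)[C@@H]1CO[Si](CC)(CC)CC | intermediate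
16 | (2S,3R,4S,5S)-2,4-di-Ar-4-hydroxy-3-[(triethylsilyloxy)methyl]tetrahydropyran-5-yl methanesulfonate (2,3-trans, 3,5-cis, mesylate equatorial) | [C@H]1(c2ccc(O[Si](C(C)C)(C(C)C)C(C)C)c(OC)c2)OC[C@H](OS(C)(=O)=O)[C@@](O)(c3ccc(O[Si](C(C)C)(C(C)C)C(C)C)c(OC)c3)[C@@H]1CO[Si](CC)(CC)CC | intermediate
17 | diethylaluminium alkoxide of 16 | [C@H]1(c2ccc(O[Si](C(C)C)(C(C)C)C(C)C)c(OC)c2)OC[C@H](OS(C)(=O)=O)[C@@](O[Al](CC)CC)(c3ccc(O[Si](C(C)C)(C(C)C)C(C)C)c(OC)c3)[C@@H]1CO[Si](CC)(CC)CC | intermediate (not isolated)
18 | (2S,3R,4R)-2-Ar-4-(Ar-carbonyl)-3-[(triethylsilyloxy)methyl]tetrahydrofuran (2,3-trans, 3,4-cis) | COc1cc(C(=O)[C@H]2CO[C@H](c3ccc(O[Si](C(C)C)(C(C)C)C(C)C)c(OC)c3)[C@H]2CO[Si](CC)(CC)CC)ccc1O[Si](C(C)C)(C(C)C)C(C)C | intermediate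
19 | (2S,3R,4R)-2-Ar-4-[(S)-Ar(hydroxy)methyl]-3-[(triethylsilyloxy)methyl]tetrahydrofuran | COc1cc([C@@H](O)[C@H]2CO[C@H](c3ccc(O[Si](C(C)C)(C(C)C)C(C)C)c(OC)c3)[C@H]2CO[Si](CC)(CC)CC)ccc1O[Si](C(C)C)(C(C)C)C(C)C | intermediate
20 | {(2S,3R,4R)-2-Ar-4-[(S)-Ar(hydroxy)methyl]tetrahydrofuran-3-yl}methanol | COc1cc([C@@H](O)[C@H]2CO[C@H](c3ccc(O[Si](C(C)C)(C(C)C)C(C)C)c(OC)c3)[C@H]2CO)ccc1O[Si](C(C)C)(C(C)C)C(C)C | intermediate
21 | p-coumaric acid | OC(=O)/C=C/c1ccc(O)cc1 | starting material
22 | tert-butyldimethylsilyl (E)-3-[4-(tert-butyldimethylsilyloxy)phenyl]acrylate | CC(C)(C)[Si](C)(C)OC(=O)/C=C/c1ccc(O[Si](C)(C)C(C)(C)C)cc1 | intermediate (not isolated)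
23 | (E)-3-[4-(tert-butyldimethylsilyloxy)phenyl]acrylic acid | OC(=O)/C=C/c1ccc(O[Si](C)(C)C(C)(C)C)cc1 | intermediate
24 | {(2S,3R,4R)-2-Ar-4-[(S)-Ar(hydroxy)methyl]tetrahydrofuran-3-yl}methyl (E)-3-[4-(tert-butyldimethylsilyloxy)phenyl]acrylate | COc1cc([C@@H](O)[C@H]2CO[C@H](c3ccc(O[Si](C(C)C)(C(C)C)C(C)C)c(OC)c3)[C@H]2COC(=O)/C=C/c2ccc(O[Si](C)(C)C(C)(C)C)cc2)ccc1O[Si](C(C)C)(C(C)C)C(C)C | intermediate
25 | {(2S,3R,4R)-2-(4-hydroxy-3-methoxyphenyl)-4-[(S)-hydroxy(4-hydroxy-3-methoxyphenyl)methyl]tetrahydrofuran-3-yl}methyl (E)-3-(4-hydroxyphenyl)acrylate | COc1cc([C@@H](O)[C@H]2CO[C@H](c3ccc(O)c(OC)c3)[C@H]2COC(=O)/C=C/c2ccc(O)cc2)ccc1O | target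

## Step count and least certain steps

Total: 15 steps. Longest linear sequence: 13 steps from 1 (steps 1–6, 8–12, 14, 15); steps 7 and 13 prepare the side fragments 13 and 23.

Step 10 (key step). The tertiary benzylic C–O bond may ionise in competition with the shift and lead to elimination. An ethyl group or hydride may be transferred from aluminium to the new ketone. The cis ketone may epimerise or ring-open on work-up. The fallback sets out from 15 and returns to the route at 18. The diol is treated with Tf2O and 2,6-di-tert-butyl-4-methylpyridine in CH2Cl2 at −78 °C to give the secondary triflate F1, which should rearrange on warming to −20 °C in the buffered, metal-free medium. Here the leaving group alone supplies the pull and the free tertiary hydroxyl the push, as in the ring contractions of pyranoside triflates and the classical solvolytic rearrangements of 2-hydroxy sulfonates, with the same antiperiplanar ring bond migrating.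

Step 3. Monomeric formaldehyde may oligomerise, a second hydroxymethyl group may be introduced, and the aldolate may revert on warming. The fallback sets out from 5 and returns at 7. The lithium enolate is trapped with Me3SiCl to give the silyl dienol ether (S)-2-Ar-4-(trimethylsilyloxy)-2H-pyran F2. This is hydroxymethylated with commercial aqueous formaldehyde and Yb(OTf)3 (10 mol %) in THF/H2O, a Mukaiyama aldol reaction in water; attack at C3 anti to the aryl group regenerates the vinylogous ester as 7.

Step 6. Under base the ketol may transpose through the enediol, the silyloxy group may be eliminated from the C3 enolate, or epimerisation may stop short. The fallback sets out from 10 and returns at 15, correcting C5 by oxidation and reduction once the enolisable ketone is gone. The unequilibrated mixture 10 is taken through the aryl addition of step 8; its (5S) component gives 15 directly and its (5R) component gives the C5-epimeric diol F3 (drawn for equatorial delivery of the aryl group), which is separated by chromatography. F3 is oxidised with Dess–Martin periodinane (NaHCO3, CH2Cl2) to the hydroxy ketone F4, which has no stereocentre next to the carbonyl group that could enolise. Reduction of F4 with NaBH4/CeCl3·7H2O in MeOH at −40 °C should deliver hydride axially and give the equatorial alcohol 15.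

Step 8. The basic Grignard reagent may enolise the hindered, doubly α-substituted ketone, with loss of configuration at C5 or C3 or elimination of silanolate, and conversion may be low. The fallback sets out from 11 and returns at 16. The order of events is reversed: 11 is mesylated first (MsCl, Et3N, CH2Cl2, −20 °C) to the α-mesyloxy ketone F5, whose carbonyl group is more electrophilic and which carries no acidic hydroxyl. It then needs only 1.2 equiv of 14 in THF at −78 °C to give 16 directly, an addition known for α-mesyloxy ketones on the way to aluminium-promoted rearrangements.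

Step 11. The branched ring carbon C4 may rival the aryl group as the large substituent in the catalyst complex, or the substrate's own facial bias may oppose the catalyst, so that facial discrimination at C7 is poor. The fallback sets out from 18 and returns at 19, with stoichiometric recycling in place of catalyst control. Reduction with NaBH4/CeCl3·7H2O in MeOH at −78 °C gives 19 together with its C7 epimer F6. The two are separated by chromatography, and F6 is oxidised back to 18 with MnO2 in CH2Cl2 (neutral, so C4 is not touched) and reduced again.

Further compounds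
F1 | step 10 | (2S,3R,4S,5S)-2,4-di-Ar-4-hydroxy-3-[(triethylsilyloxy)methyl]tetrahydropyran-5-yl trifluoromethanesulfonate | [C@H]1(c2ccc(O[Si](C(C)C)(C(C)C)C(C)C)c(OC)c2)OC[C@H](OS(=O)(=O)C(F)(F)F)[C@@](O)(c3ccc(O[Si](C(C)C)(C(C)C)C(C)C)c(OC)c3)[C@@H]1CO[Si](CC)(CC)CC
F2 | step 3 | (S)-2-Ar-4-(trimethylsilyloxy)-2H-pyran | [C@H]1(c2ccc(O[Si](C(C)C)(C(C)C)C(C)C)c(OC)c2)OC=CC(O[Si](C)(C)C)=C1
F3 | step 6 | (2S,3R,4S,5R)-2,4-di-Ar-3-[(triethylsilyloxy)methyl]tetrahydropyran-4,5-diol (C5 epimer of 15) | [C@H]1(c2ccc(O[Si](C(C)C)(C(C)C)C(C)C)c(OC)c2)OC[C@@H](O)[C@@](O)(c3ccc(O[Si](C(C)C)(C(C)C)C(C)C)c(OC)c3)[C@@H]1CO[Si](CC)(CC)CC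
F4 | step 6 | (2S,3R,4S)-2,4-di-Ar-4-hydroxy-3-[(triethylsilyloxy)methyl]tetrahydropyran-5-one | [C@H]1(c2ccc(O[Si](C(C)C)(C(C)C)C(C)C)c(OC)c2)OCC(=O)[C@@](O)(c3ccc(O[Si](C(C)C)(C(C)C)C(C)C)c(OC)c3)[C@@H]1CO[Si](CC)(CC)CC
F5 | step 8 | (2S,3R,5S)-2-Ar-4-oxo-3-[(triethylsilyloxy)methyl]tetrahydropyran-5-yl methanesulfonate | [C@H]1(c2ccc(O[Si](C(C)C)(C(C)C)C(C)C)c(OC)c2)OC[C@H](OS(C)(=O)=O)C(=O)[C@@H]1CO[Si](CC)(CC)CC
F6 | step 11 | (2S,3R,4R)-2-Ar-4-[(R)-Ar(hydroxy)methyl]-3-[(triethylsilyloxy)methyl]tetrahydrofuran (C7 epimer of 19) | COc1cc([C@H](O)[C@H]2CO[C@H](c3ccc(O[Si](C(C)C)(C(C)C)C(C)C)c(OC)c3)[C@H]2CO[Si](CC)(CC)CC)ccc1O[Si](C(C)C)(C(C)C)C(C)C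
A1 | alternative 1 | [(2S,3R)-3-[3-methoxy-4-(triisopropylsilyloxy)phenyl]oxiran-2-yl]methanol (cis) | OC[C@@H]1O[C@@H]1c1ccc(O[Si](C(C)C)(C(C)C)C(C)C)c(OC)c1
A2 | alternative 1 | dimethyl 2-[3-methoxy-4-(triisopropylsilyloxy)benzylidene]malonate | COC(=O)C(=Cc1ccc(O[Si](C(C)C)(C(C)C)C(C)C)c(OC)c1)C(=O)OC
A3 | alternative 1 | methyl diexo-2,6-bis[3-methoxy-4-(triisopropylsilyloxy)phenyl]-8-oxo-3,7-dioxabicyclo[3.3.0]octane-1-carboxylate | COc1cc([C@@H](O4)[C@H]2CO[C@H](c3ccc(O[Si](C(C)C)(C(C)C)C(C)C)c(OC)c3)[C@@]2(C(=O)OC)C4=O)ccc1O[Si](C(C)C)(C(C)C)C(C)C
A4 | alternative 2 | 1-(allyloxy)-4-{chloro[(trimethylsilyl)methoxy]methyl}-2-methoxybenzene | ClC(OC[Si](C)(C)C)c1ccc(OCC=C)c(OC)c1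
A5 | alternative 2 | (S)-5-[4-(allyloxy)-3-methoxyphenyl]furan-2(5H)-one | O=C1C=C[C@@H](c2ccc(OCC=C)c(OC)c2)O1
A6 | alternative 2 | diexo-2,6-bis[4-(allyloxy)-3-methoxyphenyl]-3,7-dioxabicyclo[3.3.0]octan-8-one | COc1cc([C@@H](O4)[C@H]2CO[C@H](c3ccc(OCC=C)c(OC)c3)[C@H]2C4=O)ccc1OCC=C
A7 | alternative 3 | dimethyl 2,3-bis[4-(tert-butyldimethylsilyloxy)-3-methoxybenzoyl]succinate (epimerising mixture) | COC(=O)C(C(=O)c1ccc(O[Si](C)(C)C(C)(C)C)c(OC)c1)C(C(=O)OC)C(=O)c1ccc(O[Si](C)(C)C(C)(C)C)c(OC)c1
A8 | alternative 3 | diexo-2,6-bis[4-(tert-butyldimethylsilyloxy)-3-methoxyphenyl]-3,7-dioxabicyclo[3.3.0]octane-4,8-dione | COc1cc([C@@H](O4)[C@H]2C(=O)O[C@H](c3ccc(O[Si](C)(C)C(C)(C)C)c(OC)c3)[C@H]2C4=O)ccc1O[Si](C)(C)C(C)(C)C
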